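**Retrosynthetic overview**
1. Last bond, C9–C10, closes the ten-membered carbocycle C1–C10. A retro decarboxylative Claisen ring contraction leads to the 14-membered macrolactone 24, where C9 carries a temporary carboxyl group esterified to a 12β oxygen of ring A (alkene at C10=C11).
2. Enabling feature: C9–C10 lies between the butenolide alkene C8=C17 and the ring A alkene C11=C12. C10 ends an allyl unit C10–C11–C12 (retron O=C–C9–C10–C11=C12). C9 is a vinylogous α-position of lactone carbonyl C19, so a carboxyl on C9 gives a glutaconate that enolises softly and then leaves as CO2.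
3. 24 comes from ring A alcohol 10 and butenolide acid 21 by Mitsunobu esterification (C12–O) and B-alkyl Suzuki–Miyaura macrocyclisation (C4–C5, 5Z retained).
4. 10 comes from (S)-carvone: formylation/methylation (C1), vinylation (C2), Criegee rearrangement (C14 acetate), Luche reduction, 1,3-transposition. 21 comes from but-2-yn-1-ol: (Z)-iodoalkene, asymmetric propynylation (C7), allylmagnesiation/carboxylation.
5. Ring order: ring A (present in carvone), butenolide (step 11), temporary macrolactone (step 15), ten-membered ring (step 16, last).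

Key step: step 16

Conventions: briarane numbering is used throughout. C1 is the quaternary carbon, C2 the propionyloxy carbon, C5=C6 the ring alkene, C7 the lactone carbinol, C8=C17 the butenolide alkene and C19 the lactone carbonyl. C10 is the ring-fusion CH, C11=C12 the ring A alkene, C14 the acetoxy carbon and C15 the methyl on C1. β is the face of ring A that carries C15; α is the opposite face.
Assumption: the sense of induction of (−)-MIB (step 3) and (S,S)-ProPhenol (step 10) follows their usual mnemonics; if either is reversed on these substrates, the antipodal ligand is used.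

**Step 1**
Reactants: 1 (S)-(+)-carvone
Product: 2 (Z)-6-(hydroxymethylidene)carvone (chelated enol of 6-formylcarvone; isopropenyl at C14 α)
Conditions: LiN(iPr)2, THF, −78 °C; HCO2CH2CF3; then 1 M HCl
Reagents that add atoms: 2,2,2-trifluoroethyl formate O=COCC(F)(F)F
Why: Claisen-type C-formylation of the kinetic cross-conjugated lithium enolate (C1 is the only sp3 α-position) by the activated formate; the product rests as its chelated (Z)-enol and the carvone stereocentre (C14) is untouched.

**Step 2**
Reactants: 2 (Z)-6-(hydroxymethylidene)carvone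
Product: 3 6-formyl-6-methylcarvone (C15 β; CHO = C2 α; isopropenyl α)
Conditions: MeI, K2CO3, acetone, 25–40 °C
Reagents that add atoms: iodomethane CI
Why: C-alkylation of a β-keto aldehyde enolate; allylic strain with the exocyclic enolate pushes the C14 isopropenyl group pseudo-axial on the α face, so iodomethane enters from the β face and sets quaternary C1 with C15 trans to isopropenyl and C2 cis to it.

**Step 3**
Reactants: 3 6-formyl-6-methylcarvone
Product: 4 (2S)-allylic alcohol (6-[(1S)-1-hydroxyprop-2-enyl]-6-methylcarvone)
Conditions: CH2=CHMgBr + ZnCl2 (dioxane, filtered) gives Zn(CH=CH2)2; (−)-MIB (10 mol %), toluene, 0 °C; then H2O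
Reagents that add atoms: vinylmagnesium bromide C=C[Mg]Br
Why: amino-alcohol-catalysed enantioselective vinylzinc addition to an aldehyde, chemoselective for CHO over the doubly flanked enone carbonyl; the ligand sets (2S) and the dipole-minimised (Cornforth) approach past the small C15 methyl points the same way.

**Step 4**
Reactants: 4 (2S)-allylic alcohol
Product: 5 (2S)-propionate of 4
Conditions: (EtCO)2O, Et3N, DMAP, CH2Cl2, 0 to 25 °C
Reagents that add atoms: propionic anhydride CCC(=O)OC(=O)CC
Why: DMAP-catalysed (Steglich-type) acylation installs the final C2 propionate early and deactivates the neighbouring vinyl group towards ozone; no stereocentre is affected.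

**Step 5**
Reactants: 5 (2S)-propionate
Product: 8 14α-acetoxy enone, via methoxy hydroperoxide 6 (not isolated), via peracetate 7 (not isolated)
Conditions: O3 (Sudan Red 7B end point), CH2Cl2/MeOH, −78 °C; then Ac2O, Et3N, DMAP, CH2Cl2, 0 to 40 °C
Reagents that add atoms: ozone [O-][O+]=O; methanol CO
Why: ozonolysis in methanol then Criegee rearrangement of the peracetate; the isopropenyl group is the most electron-rich alkene (enone alkene and ester-flanked vinyl are deactivated), C14 migrates from carbon to oxygen with retention, and the target's acetyl group is made from the former isopropenyl carbons.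

**Step 6**
Reactants: 8 14α-acetoxy enone
Product: 9 10α-allylic alcohol (C11=C12)
Conditions: NaBH4, CeCl3·7H2O, MeOH, −78 to −20 °C
Reagents that add atoms: none
Why: Luche reduction (1,2-selective, esters untouched); hydride adds axially from the β face, anti to the pseudo-axial C2 side chain on C1, giving the 10α alcohol cis to the 14α acetate, as in carvone to cis-carveol.

**Step 7**
Reactants: 9 10α-allylic alcohol
Product: 10 12α-allylic alcohol (C10=C11)
Conditions: Ph3SiOReO3 (5 mol %), Et2O, −40 to 0 °C
Reagents that add atoms: none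
Why: rhenium-oxo-catalysed 1,3-transposition of an allylic alcohol, a suprafacial [3,3] oxygen shift on rhenium that carries oxygen from C10α to C12α and moves the alkene to C10=C11; release of crowding between OH and quaternary C1 should favour 10.

**Step 8**
Reactants: 11 but-2-yn-1-ol
Product: 13 (Z)-3-iodobut-2-en-1-ol, via cyclic vinylalanate 12 (not isolated)
Conditions: NaAlH2(OCH2CH2OMe)2, THF, 0 to 25 °C; I2, −78 °C; then H2O
Reagents that add atoms: iodine II
Why: hydroxyl-directed trans-hydroalumination places aluminium on the distal carbon in a five-membered alanate, and iodinolysis with retention gives only the (Z)-iodoalkene, the future 5Z geometry.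

**Step 9**
Reactants: 13 (Z)-3-iodobut-2-en-1-ol
Product: 14 (Z)-3-iodobut-2-enal
Conditions: MnO2, CH2Cl2, 25 °C, dark
Reagents that add atoms: none
Why: allylic alcohol oxidation with MnO2 under neutral conditions, which should leave the (Z)-iodoalkene geometry intact.

**Step 10**
Reactants: 14 (Z)-3-iodobut-2-enal
Product: 15 (4R,5Z)-6-iodohept-5-en-2-yn-4-ol
Conditions: propyne, Me2Zn, (S,S)-ProPhenol (10 mol %), Ph3P=O (20 mol %), toluene, 4 °C; then H2O
Reagents that add atoms: propyne CC#C
Why: zinc/ProPhenol-catalysed enantioselective alkynylation of an α,β-unsaturated aldehyde; the dinuclear zinc catalyst selects the aldehyde face and sets C7 as (R).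

**Step 11**
Reactants: 15 (4R,5Z)-6-iodohept-5-en-2-yn-4-ol
Product: 18 (5R)-4-allyl-5-[(Z)-2-iodoprop-1-enyl]-3-methylfuran-2(5H)-one, via oxamagnesacycle 16 (not isolated), via hydroxy acid 17 (not isolated)
Conditions: CH2=CHCH2MgCl (excess), THF/toluene, 25 to 60 °C; CO2, 0 °C; 2 M HCl
Reagents that add atoms: allylmagnesium chloride C=CC[Mg]Cl; carbon dioxide O=C=O
Why: alkoxide-directed anti-carbomagnesiation of a propargylic alcohol puts allyl on proximal C8 and magnesium on C17 in a five-membered chelate, carboxylation with retention places C19 cis to the C7 oxygen, and acid closes the butenolide without touching C7; iodine–magnesium exchange is not expected because the allyl anion is the more stable carbanion.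

**Step 12**
Reactants: 18 allyl butenolide
Product: 20 (5R)-5-[(Z)-2-iodoprop-1-enyl]-3-methyl-4-(2-oxoethyl)furan-2(5H)-one, via diol 19 (not isolated)
Conditions: OsO4 (2 mol %), NaIO4, 2,6-lutidine, dioxane/H2O, 25 °C
Reagents that add atoms: sodium periodate [Na+].[O-]I(=O)(=O)=O (terminal oxygen source, relayed by OsO4)
Why: Lemieux–Johnson cleavage; OsO4 attacks the only unhindered, electronically neutral alkene (terminal allyl) and spares the iodoalkene and the electron-poor tetrasubstituted butenolide alkene.

**Step 13**
Reactants: 20 butenolide acetaldehyde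
Product: 21 (5R)-4-(carboxymethyl)-5-[(Z)-2-iodoprop-1-enyl]-3-methylfuran-2(5H)-one
Conditions: NaClO2, NaH2PO4, 2-methylbut-2-ene, t-BuOH/H2O, 0 to 25 °C
Reagents that add atoms: sodium chlorite [Na+].[O-]Cl=O
Why: Pinnick oxidation, mild enough for the enolisable aldehyde, the iodoalkene and the C7 stereocentre.

**Step 14**
Reactants: 10 12α-allylic alcohol; 21 butenolide acetic acid
Product: 22 12β-ester of 21 (open-chain diene iodide)
Conditions: PPh3, DIAD, toluene/THF, 0 °C
Reagents that add atoms: none
Why: Mitsunobu esterification; SN2 displacement of the activated 12α oxygen by the carboxylate inverts C12 to the 12β ester needed for the later chirality transfer (as in the known inversion of cis-carveol), while SN2' attack at neopentyl C10 is blocked.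

**Step 15**
Reactants: 22 12β-ester
Product: 24 14-membered macrolactone (C12β–O–CO–C9; C10=C11; 5Z), via B-alkyl-9-BBN 23 (not isolated)
Conditions: 9-BBN-H, THF, 25 °C; then slow addition to PdCl2(dppf) (15 mol %), AsPh3, Cs2CO3, DMF/THF/H2O, 1 mM, 25–45 °C
Reagents that add atoms: none
Why: 9-BBN hydroborates only the monosubstituted C3=C4 alkene, and the intramolecular B-alkyl Suzuki–Miyaura coupling joins C4 to C5 with retention of the (Z)-iodoalkene geometry under high dilution, closing the temporary macrolactone; allylic esters are known to survive these room-temperature conditions and no stereocentre is formed.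

**Step 16**
Reactants: 24 14-membered macrolactone
Product: 27 target CNP0112230.1, via silyl ketene acetal 25 (not isolated), via silyl ester 26 (not isolated)
Conditions: N,O-bis(trimethylsilyl)acetamide (2 equiv), KOAc (0.2 equiv), toluene, 110 °C (or microwave, 150 °C); then H2O, silica gel
Reagents that add atoms: none
Why: Proposed new method: BSA/KOAc silylates only the doubly activated C9 methylene (the CH2 of a glutaconate, flanked by the ester carbonyl and, through C8=C17, by C19), and ketene acetal 25 undergoes a transannular Ireland–Claisen [3,3] shift in which C9 bonds to C10, the C12–O bond breaks and the ring A alkene moves from C10=C11 to C11=C12; acetate then desilylates 26, whose carboxylate is a vinylogous malonate and loses CO2, and protonation at C9 restores the conjugated butenolide. The closest known reaction types are the decarboxylative Claisen rearrangement of allylic sulfonylacetates and malonates under these same reagents and the alicyclic Claisen rearrangement that contracts macrolactones by four ring atoms; their merger on a glutaconate-type macrolactone is the new element. One ring is closed, the ten-membered carbocycle C1–C10, by transannular C9–C10 bond formation across the 14-membered lactone through a six-centre transition state (ring contraction 14 to 10), and the temporary lactone disappears in the same event. The only lasting new stereocentre, C10, is set by suprafacial 1,3-chirality transfer from the pseudo-axial 12β C–O bond, so C9 arrives on the β face, cis to C15 and trans to the pseudo-axial α C2 chain, while the transient C9 centre is erased by decarboxylation. The step needs chemoselective enolisation (secured by the far higher acidity of C9–H than of the acetate, propionate and C7–H positions), regiocontrol (secured by the concerted shift, which can deliver C9 only to C10) and retention at C7 (secured by the weak acetate base).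

**Compound list**
1 | (S)-(+)-carvone | O=C1C(C)=CC[C@H](C(C)=C)C1 | starting material
2 | (Z)-6-(hydroxymethylidene)carvone | O/C=C1\C(=O)C(C)=CC[C@@H]1C(C)=C | intermediate
3 | 6-formyl-6-methylcarvone (C15 β, CHO α, isopropenyl α) | O=C1C(C)=CC[C@H](C(C)=C)[C@]1(C)C=O | intermediate
4 | (2S)-allylic alcohol | O=C1C(C)=CC[C@H](C(C)=C)[C@]1(C)[C@@H](O)C=C | intermediate
5 | (2S)-propionate | O=C1C(C)=CC[C@H](C(C)=C)[C@]1(C)[C@@H](OC(=O)CC)C=C | intermediate
6 | methoxy hydroperoxide (side-chain carbon unassigned) | O=C1C(C)=CC[C@H](C(C)(OC)OO)[C@]1(C)[C@@H](OC(=O)CC)C=C | intermediate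
7 | peracetate of 6 | O=C1C(C)=CC[C@H](C(C)(OC)OOC(C)=O)[C@]1(C)[C@@H](OC(=O)CC)C=C | intermediate
8 | 14α-acetoxy enone | O=C1C(C)=CC[C@H](OC(C)=O)[C@]1(C)[C@@H](OC(=O)CC)C=C | intermediate
9 | 10α-allylic alcohol | O[C@@H]1C(C)=CC[C@H](OC(C)=O)[C@]1(C)[C@@H](OC(=O)CC)C=C | intermediate
10 | 12α-allylic alcohol (C10=C11) | C1=C(C)[C@H](O)C[C@H](OC(C)=O)[C@]1(C)[C@@H](OC(=O)CC)C=C | intermediate
11 | but-2-yn-1-ol | CC#CCO | starting material
12 | cyclic sodium vinylalanate | CC1=CCO[Al-]1(OCCOC)OCCOC.[Na+] | intermediate
13 | (Z)-3-iodobut-2-en-1-ol | I/C(C)=C\CO | intermediate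
14 | (Z)-3-iodobut-2-enal | I/C(C)=C\C=O | intermediate
15 | (4R,5Z)-6-iodohept-5-en-2-yn-4-ol | I/C(C)=C\[C@@H](O)C#CC | intermediate
16 | oxamagnesacycle (C17–Mg–O chelate) | I/C(C)=C\[C@H]1O[Mg]C(C)=C1CC=C | intermediate
17 | (Z)-hydroxy acid (C7–OH cis to CO2H) | I/C(C)=C\[C@@H](O)/C(CC=C)=C(\C(=O)O)C | intermediate
18 | (5R)-4-allyl-5-[(Z)-2-iodoprop-1-enyl]-3-methylfuran-2(5H)-one | I/C(C)=C\[C@H]1OC(=O)C(C)=C1CC=C | intermediate
19 | diol from 18 (carbinol unassigned) | I/C(C)=C\[C@H]1OC(=O)C(C)=C1CC(O)CO | intermediate
20 | butenolide acetaldehyde | I/C(C)=C\[C@H]1OC(=O)C(C)=C1CC=O | intermediate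
21 | butenolide acetic acid | I/C(C)=C\[C@H]1OC(=O)C(C)=C1CC(=O)O | intermediate
22 | 12β-ester | C1=C(C)[C@@H](OC(=O)CC2=C(C)C(=O)O[C@@H]2/C=C(\I)C)C[C@H](OC(C)=O)[C@]1(C)[C@@H](OC(=O)CC)C=C | intermediate
23 | B-alkyl-9-BBN of 22 | C1=C(C)[C@@H](OC(=O)CC2=C(C)C(=O)O[C@@H]2/C=C(\I)C)C[C@H](OC(C)=O)[C@]1(C)[C@@H](OC(=O)CC)CCB3C4CCCC3CCC4 | intermediate
24 | 14-membered macrolactone | CCC(=O)O[C@H]1CC/C(C)=C\[C@H]2OC(=O)C(C)=C2CC(=O)O[C@H]3C[C@H](OC(C)=O)[C@@]1(C)C=C3C | intermediate
25 | silyl ketene acetal (C9=C geometry unassigned) | CCC(=O)O[C@H]1CC/C(C)=C\[C@H]2OC(=O)C(C)=C2C=C(O[Si](C)(C)C)O[C@H]3C[C@H](OC(C)=O)[C@@]1(C)C=C3C | intermediate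
26 | C9-carboxylic trimethylsilyl ester (C9 unassigned, erased) | CCC(=O)O[C@H]1CC/C(C)=C\[C@H]2OC(=O)C(C)=C2C(C(=O)O[Si](C)(C)C)[C@H]2C(C)=CC[C@H](OC(C)=O)[C@]12C | intermediate
27 | CNP0112230.1, (1S,2S,5Z,7R,10S,14S)-14-acetoxy-2-propanoyloxybriara-5,8(17),11-triene 7,19-lactone | CCC(=O)O[C@H]1CC/C(C)=C\[C@H]2OC(=O)C(C)=C2C[C@H]2C(C)=CC[C@H](OC(C)=O)[C@]12C | target

**Totals**
Total step count: 16. Longest linear sequence: 10 (steps 1–7, then 14–16).

**Steps most likely to fail**

*Step 16 (new method).*
- Risk: the transannular shift may be too slow, because the C9 terminus must reach the β face of C10 across the bridged ring A. Elimination or ionisation of the allylic ester, or slow epimerisation at C7 on long heating, could then overtake it.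
- Fallback: reverse the order of the two carbon–carbon bond formations, setting out from 22.
 - Soft enolisation (Me3SiOTf, Et3N) gives the open-chain silyl ketene acetal F1.
 - An ordinary, unstrained Ireland–Claisen rearrangement and aqueous work-up give the C9 carboxylic acid F2.
 - Gentle heating decarboxylates this vinylogous malonic acid to the seco diene iodide F3.
 - 9-BBN-H converts F3 into the B-alkyl-9-BBN F4.
 - A B-alkyl Suzuki–Miyaura macrocyclisation (PdCl2(dppf), AsPh3, Cs2CO3, high dilution) closes the ten-membered ring at C4–C5 and returns to the route at 27.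

*Step 15.*
- Risk: oligomerisation, protodeboronation, or premature ionisation of the allylic glutaconate ester by zerovalent palladium under the basic conditions may compete with ring closure.
- Fallback: couple first and lactonise afterwards, setting out from 10 and 21.
 - 21 is protected as the 2-(trimethylsilyl)ethyl ester F5.
 - 10 is treated with two equivalents of 9-BBN-H to give the bis-boron compound F6.
 - Intermolecular Suzuki–Miyaura coupling gives the hydroxy ester F7.
 - Bu4NF/AcOH releases the seco acid F8.
 - A Mitsunobu macrolactonisation (PPh3, DIAD, high dilution, inversion at C12) returns to the route at 24.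

*Step 7.*
- Risk: the equilibrium may stay incomplete, or ionisation to the allyl cation may cause loss of stereochemical integrity or elimination to a diene.
- Fallback: an irreversible three-operation transposition from 9.
 - Hydroxyl-directed epoxidation (VO(acac)2, t-BuOOH) gives the 11α,12α-epoxy alcohol F9.
 - Thiocarbonyldiimidazole gives the thiocarbonylimidazolide F10.
 - Bu3SnH/AIBN generates the C10 radical, which opens the epoxide (the radical variant of the Wharton transposition). This returns to the route at 10.

**Further compounds**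
F1 | step 16 | open-chain silyl ketene acetal of 22 | C1=C(C)[C@@H](OC(O[Si](C)(C)C)=CC2=C(C)C(=O)O[C@@H]2/C=C(\I)C)C[C@H](OC(C)=O)[C@]1(C)[C@@H](OC(=O)CC)C=C
F2 | step 16 | C9 carboxylic acid after open-chain Ireland–Claisen rearrangement (C9 unassigned) | OC(=O)C(C1=C(C)C(=O)O[C@@H]1/C=C(\I)C)[C@H]2C(C)=CC[C@H](OC(C)=O)[C@]2(C)[C@@H](OC(=O)CC)C=C
F3 | step 16 | seco diene iodide (C9–C10 formed, C4–C5 open) | C(C1=C(C)C(=O)O[C@@H]1/C=C(\I)C)[C@H]2C(C)=CC[C@H](OC(C)=O)[C@]2(C)[C@@H](OC(=O)CC)C=C
F4 | step 16 | B-alkyl-9-BBN of F3 | C(C1=C(C)C(=O)O[C@@H]1/C=C(\I)C)[C@H]2C(C)=CC[C@H](OC(C)=O)[C@]2(C)[C@@H](OC(=O)CC)CCB3C4CCCC3CCC4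
F5 | step 15 | 2-(trimethylsilyl)ethyl ester of 21 | I/C(C)=C\[C@H]1OC(=O)C(C)=C1CC(=O)OCC[Si](C)(C)C
F6 | step 15 | bis-boron compound from 10 (C4–B and O12–B) | C1=C(C)[C@H](OB5C6CCCC5CCC6)C[C@H](OC(C)=O)[C@]1(C)[C@@H](OC(=O)CC)CCB3C4CCCC3CCC4
F7 | step 15 | coupled 12α-hydroxy silylethyl ester | CCC(=O)O[C@@H](CC/C(C)=C\[C@H]1OC(=O)C(C)=C1CC(=O)OCC[Si](C)(C)C)[C@]2(C)C=C(C)[C@H](O)C[C@@H]2OC(C)=O
F8 | step 15 | seco hydroxy acid | CCC(=O)O[C@@H](CC/C(C)=C\[C@H]1OC(=O)C(C)=C1CC(=O)O)[C@]2(C)C=C(C)[C@H](O)C[C@@H]2OC(C)=O
F9 | step 7 | 11α,12α-epoxy-10α-alcohol | O[C@@H]1[C@]2(C)O[C@@H]2C[C@H](OC(C)=O)[C@]1(C)[C@@H](OC(=O)CC)C=C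
F10 | step 7 | thiocarbonylimidazolide of F9 | S=C(n3ccnc3)O[C@@H]1[C@]2(C)O[C@@H]2C[C@H](OC(C)=O)[C@]1(C)[C@@H](OC(=O)CC)C=C
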